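**Assumption:** the target SMILES has no stereocentre and no stereo descriptor, so it is made as the single achiral compound; rotamers about the indole–quinone bonds are not distinguished.

## Retrosynthetic overview

1. Target 14 ⇐ O-methylation of dihydroxyquinone 13 ⇐ hydrolysis (C–Cl to C–O) of 2,5-dichloro-3,6-bis(indolyl)quinone 12.
2. 12 ⇐ two successive intermolecular Michael additions of indole 7 (C3 nucleophile) to purchased 2,5-dichloro-1,4-benzoquinone 8, each followed by reoxidation. These make both indole–quinone C–C bonds.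
3. Indole 7 ⇐ Madelung cyclisation of o-toluidide 6. The pyrrole ring is the only ring formed, and it is closed before the quinone is attached.
4. 6 ⇐ 2-methylaniline 4 + 2,2-dimethylbut-3-enoic acid 3 ⇐ prenylmagnesium chloride 2 + CO2, which sets the quaternary 1,1-dimethylallyl carbon.

## Route

Step 1
Reactants: 1 1-chloro-3-methylbut-2-ene (prenyl chloride)
Product: 3 2,2-dimethylbut-3-enoic acid, via prenylmagnesium chloride 2 (not isolated)
Conditions: Mg turnings (3 equiv), THF, 0–10 °C, slow addition of 1; then CO2 gas, −20 °C → rt; 2 M HCl work-up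
Reagents that add atoms: carbon dioxide (O=C=O)
Why: Grignard carboxylation of an allylic Grignard reagent proceeds with allylic transposition (SE2') at the more substituted terminus, giving the α,α-dimethyl acid with the terminal vinyl group; no stereocentre is formed.

Step 2
Reactants: 3 2,2-dimethylbut-3-enoic acid; 4 2-methylaniline (o-toluidine)
Product: 6 2,2-dimethyl-N-(2-methylphenyl)but-3-enamide, via 2,2-dimethylbut-3-enoyl chloride 5 (not isolated)
Conditions: (COCl)2 (1.1 equiv), N,N-dimethylformamide (cat.), CH2Cl2, 0 °C → rt; then 4 (1.0 equiv), Et3N (2.5 equiv), CH2Cl2, 0 °C → rt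
Reagents that add atoms: none
Why: Acid chloride formation followed by N-acylation of the aniline is routine, and the acid has no α-hydrogen, so neither ketene formation nor alkene migration can occur.

Step 3
Reactants: 6 2,2-dimethyl-N-(2-methylphenyl)but-3-enamide
Product: 7 2-(2-methylbut-3-en-2-yl)-1H-indole
Conditions: n-BuLi (3.0 equiv), THF, −20 °C → rt, 16 h; H2O quench
Reagents that add atoms: none
Why: Madelung indole synthesis in its organolithium (Houlihan) form: deprotonation at N–H and at the ortho-methyl group lets the benzylic carbanion add to the non-enolisable amide carbonyl, and loss of the oxygen aromatises to the indole; the isolated vinyl group is inert to n-BuLi at these temperatures.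

Step 4
Reactants: 7 2-(2-methylbut-3-en-2-yl)-1H-indole; 8 2,5-dichloro-1,4-benzoquinone (1.5 equiv)
Product: 10 2,5-dichloro-3-[2-(2-methylbut-3-en-2-yl)-1H-indol-3-yl]cyclohexa-2,5-diene-1,4-dione, via hydroquinone adduct 9 (not isolated)
Conditions: AcOH/THF (1:1), rt, dark, N2, 24 h; then DDQ (1.05 equiv), rt, 1 h
Reagents that add atoms: none
Why: Acid-promoted intermolecular Michael addition of the enamine-like indole C3 to the unsubstituted β-carbon of the chloro-enone gives the aromatic hydroquinone, which DDQ dehydrogenates to the quinone; acetic acid is mild enough to spare the 1,1-dimethylallyl group and no stereocentre is formed.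

Step 5
Reactants: 10 2,5-dichloro-3-[2-(2-methylbut-3-en-2-yl)-1H-indol-3-yl]cyclohexa-2,5-diene-1,4-dione; 7 2-(2-methylbut-3-en-2-yl)-1H-indole (1.3 equiv)
Product: 12 2,5-dichloro-3,6-bis[2-(2-methylbut-3-en-2-yl)-1H-indol-3-yl]cyclohexa-2,5-diene-1,4-dione, via bis-indolyl hydroquinone 11 (not isolated)
Conditions: AcOH, 40 °C, N2, 48 h; then DDQ (1.05 equiv), CH2Cl2, rt, 1 h
Reagents that add atoms: none
Why: A second intermolecular Michael addition can only take place at the one remaining C–H carbon of the quinone, so the two indoles necessarily end up para, and DDQ oxidation returns the quinone; the step is slower because of the tert-alkyl group, hence warming and excess indole.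

Step 6
Reactants: 12 2,5-dichloro-3,6-bis[2-(2-methylbut-3-en-2-yl)-1H-indol-3-yl]cyclohexa-2,5-diene-1,4-dione
Product: 13 2,5-dihydroxy-3,6-bis[2-(2-methylbut-3-en-2-yl)-1H-indol-3-yl]cyclohexa-2,5-diene-1,4-dione
Conditions: 10% aq NaOH, MeOH, reflux, N2, 2 h; then 1 M HCl to pH 2
Reagents that add atoms: sodium hydroxide ([Na+].[OH-])
Why: The C–Cl carbons are vinylogous acyl chlorides and undergo addition–elimination (vinylic nucleophilic substitution) with oxygen nucleophiles, the very stable 2,5-dihydroxyquinone being the thermodynamic sink; indole and vinyl groups are inert to base.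

Step 7
Reactants: 13 2,5-dihydroxy-3,6-bis[2-(2-methylbut-3-en-2-yl)-1H-indol-3-yl]cyclohexa-2,5-diene-1,4-dione
Product: 14 2,5-dimethoxy-3,6-bis[2-(2-methylbut-3-en-2-yl)-1H-indol-3-yl]cyclohexa-2,5-diene-1,4-dione (target)
Conditions: TMSCHN2 (2 M in hexanes, 4 equiv), CH2Cl2/MeOH (4:1), 0 °C → rt, 1 h
Reagents that add atoms: (trimethylsilyl)diazomethane (C[Si](C)(C)C=[N+]=[N-])
Why: O-Methylation with a diazoalkane: the enolic OH groups are vinylogous carboxylic acids that protonate the reagent and are then methylated, whereas the non-acidic indole N–H and the alkenes do not react.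

## Compound list

1 | 1-chloro-3-methylbut-2-ene (prenyl chloride) | CC(C)=CCCl | starting material
2 | (3-methylbut-2-en-1-yl)magnesium chloride (prenylmagnesium chloride) | CC(C)=CC[Mg]Cl | intermediate
3 | 2,2-dimethylbut-3-enoic acid | C=CC(C)(C)C(=O)O | intermediate
4 | 2-methylaniline (o-toluidine) | Cc1ccccc1N | starting material
5 | 2,2-dimethylbut-3-enoyl chloride | C=CC(C)(C)C(=O)Cl | intermediate
6 | 2,2-dimethyl-N-(2-methylphenyl)but-3-enamide | C=CC(C)(C)C(=O)Nc1ccccc1C | intermediate
7 | 2-(2-methylbut-3-en-2-yl)-1H-indole | C=CC(C)(C)c1cc2ccccc2[nH]1 | intermediate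
8 | 2,5-dichlorocyclohexa-2,5-diene-1,4-dione (2,5-dichloro-1,4-benzoquinone) | O=C1C=C(Cl)C(=O)C=C1Cl | starting material
9 | 2,5-dichloro-3-[2-(2-methylbut-3-en-2-yl)-1H-indol-3-yl]benzene-1,4-diol | C=CC(C)(C)c1[nH]c2ccccc2c1-c1c(O)c(Cl)cc(O)c1Cl | intermediate
10 | 2,5-dichloro-3-[2-(2-methylbut-3-en-2-yl)-1H-indol-3-yl]cyclohexa-2,5-diene-1,4-dione | C=CC(C)(C)c1[nH]c2ccccc2c1C1=C(Cl)C(=O)C=C(Cl)C1=O | intermediate
11 | 2,5-dichloro-3,6-bis[2-(2-methylbut-3-en-2-yl)-1H-indol-3-yl]benzene-1,4-diol | C=CC(C)(C)c1[nH]c2ccccc2c1-c1c(O)c(Cl)c(-c2c(C(C)(C)C=C)[nH]c3ccccc23)c(O)c1Cl | intermediate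
12 | 2,5-dichloro-3,6-bis[2-(2-methylbut-3-en-2-yl)-1H-indol-3-yl]cyclohexa-2,5-diene-1,4-dione | C=CC(C)(C)c1[nH]c2ccccc2c1C1=C(Cl)C(=O)C(c2c(C(C)(C)C=C)[nH]c3ccccc23)=C(Cl)C1=O | intermediate
13 | 2,5-dihydroxy-3,6-bis[2-(2-methylbut-3-en-2-yl)-1H-indol-3-yl]cyclohexa-2,5-diene-1,4-dione | C=CC(C)(C)c1[nH]c2ccccc2c1C1=C(O)C(=O)C(c2c(C(C)(C)C=C)[nH]c3ccccc23)=C(O)C1=O | intermediate
14 | 2,5-dimethoxy-3,6-bis[2-(2-methylbut-3-en-2-yl)-1H-indol-3-yl]cyclohexa-2,5-diene-1,4-dione (achiral) | C=CC(C)(C)c1[nH]c2ccccc2c1C1=C(OC)C(=O)C(c2c(C(C)(C)C=C)[nH]c3ccccc23)=C(OC)C1=O | target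

## Summary

Total step count: 7. Longest linear sequence: 7 steps (1 → 14); indole 7 is used twice, in steps 4 and 5.

Steps most likely to fail, each with one fallback:

**Step 5 (second Michael addition, hindered by the tert-alkyl group).** The fallback sets out from 7 and comes back at 13. Indole 7 (2.2 equiv) is treated with tetrabromo-1,4-benzoquinone and Cs2CO3 in MeCN at rt. This is a base-mediated addition–elimination on a much more electrophilic perhaloquinone, needing neither acid nor oxidant. It gives first 2,3,5-tribromo-6-[2-(2-methylbut-3-en-2-yl)-1H-indol-3-yl]cyclohexa-2,5-diene-1,4-dione F3. Because the first indolyl group deactivates its neighbouring carbonyl, the second indole enters para to give 2,5-dibromo-3,6-bis[2-(2-methylbut-3-en-2-yl)-1H-indol-3-yl]cyclohexa-2,5-diene-1,4-dione F4; any 2,6-isomer is removed by chromatography. F4 is hydrolysed with aqueous NaOH in MeOH at reflux exactly as 12 is, which rejoins the route at 13.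

**Step 3 (Madelung ring closure).** The fallback sets out from 3 and comes back at 7. Acid 3 is treated with MeLi (2.2 equiv, Et2O, 0 °C → rt) to give 3,3-dimethylpent-4-en-2-one F1. F1 is condensed with phenylhydrazine (toluene, MgSO4, rt) to (E)-1-(3,3-dimethylpent-4-en-2-ylidene)-2-phenylhydrazine F2. F2 is cyclised by a Fischer indole synthesis promoted by PCl3 in toluene at rt, conditions mild enough for the allyl group. Only the methyl side of the ketone can tautomerise, so the indolisation can only give 7.

**Step 6 (hydrolysis of the hindered dichloride; the free dihydroxyquinone may be hard to obtain clean).** The fallback sets out from 12 and comes back at 14. Compound 12 is treated with anhydrous NaOMe (4 equiv) in MeOH/THF at 0 °C → rt, so that a double addition–elimination installs both methoxy groups directly. This bypasses 13 and the methylation step and makes no new compound (F0).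

## Further compounds

F1 | step 3 | 3,3-dimethylpent-4-en-2-one | CC(=O)C(C)(C)C=C
F2 | step 3 | (E)-1-(3,3-dimethylpent-4-en-2-ylidene)-2-phenylhydrazine | C/C(=N\Nc1ccccc1)C(C)(C)C=C
F3 | step 5 | 2,3,5-tribromo-6-[2-(2-methylbut-3-en-2-yl)-1H-indol-3-yl]cyclohexa-2,5-diene-1,4-dione | C=CC(C)(C)c1[nH]c2ccccc2c1C1=C(Br)C(=O)C(Br)=C(Br)C1=O
F4 | step 5 | 2,5-dibromo-3,6-bis[2-(2-methylbut-3-en-2-yl)-1H-indol-3-yl]cyclohexa-2,5-diene-1,4-dione | C=CC(C)(C)c1[nH]c2ccccc2c1C1=C(Br)C(=O)C(c2c(C(C)(C)C=C)[nH]c3ccccc23)=C(Br)C1=O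
F0 | step 6 | none | none
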